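## Retrosynthetic overview

1. The target is the dehydrative homodimer of one diarylheptanoid, (1E,3S,5S)-1,7-bis(4-hydroxyphenyl)hept-1-ene-3,5-diol: both halves map onto it with all carbinol centres S.
2. Last step, and the only ring formation: disconnect the ring C3–side-chain CH bond and the ring O1–C2 bond. One monomer is the electrophile (vinylogous p-quinone methide), the other the nucleophile (p-hydroxystyrene with its δ-OH).
3. The syn-diol monomer comes from 1,3-syn reduction of a β-hydroxy ketone.
4. The β-hydroxy ketone comes from a catalytic asymmetric Mukaiyama aldol between the enol silane of raspberry ketone and 4-silyloxycinnamaldehyde; this sets the first stereocentre.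

Assumption (catalyst sense): the (R,R)-bisphosphoramide is taken to give Re-face attack (recalled, not verified), so (S,S) is written to obtain the (S)-carbinol. The sense of the phosphoric acid in step 5 cannot be predicted; the route is written for the matched enantiomer of TRIP.

Assumption (protection): aryl O–TMS groups serve as transient protection and are removed in the aldol work-up.

## Route

**Step 1**
Reactants: 1, 4-(4-hydroxyphenyl)butan-2-one (raspberry ketone)
Product: 2, trimethyl({4-[4-(trimethylsilyloxy)phenyl]but-1-en-2-yl}oxy)silane (terminal enol silane, aryl O–TMS)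
Conditions: 1 added to LDA (2.3 equiv), THF, −78 °C; TMSCl (3 equiv), −78 °C → rt; pentane, filter, Kugelrohr
Reagents that add atoms: chlorotrimethylsilane, C[Si](C)(C)Cl (two Me3Si groups)
Why: The hindered amide base removes the phenol proton and then, under kinetic control, a methyl proton, and TMSCl O-silylates both the phenoxide and the less substituted enolate (kinetic silyl enol ether formation).

**Step 2**
Reactants: 3, (E)-3-(4-hydroxyphenyl)prop-2-enal (4-hydroxycinnamaldehyde)
Product: 4, (E)-3-[4-(trimethylsilyloxy)phenyl]prop-2-enal
Conditions: TMSCl (1.1 equiv), Et3N (1.2 equiv), CH2Cl2, 0 °C → rt; filter under N2, concentrate, use crude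
Reagents that add atoms: chlorotrimethylsilane, C[Si](C)(C)Cl
Why: Simple phenol O-silylation (the enal has no enolisable position) masks the OH so it cannot consume SiCl4 in the next step.

**Step 3**
Reactants: 2 (1.2 equiv) and 4 (1.0 equiv)
Product: 5, (5S,6E)-5-hydroxy-1,7-bis(4-hydroxyphenyl)hept-6-en-3-one (both phenols free)
Conditions: SiCl4 (1.5 equiv), (S,S)-Denmark bisphosphoramide (binaphthyldiamine-derived, pentamethylene-linked; 5 mol %), iPr2NEt (0.2 equiv), CH2Cl2, −78 °C; then sat. aq KF/1 M KH2PO4, rt
Reagents that add atoms: none
Why: Denmark Lewis-base-activated Lewis-acid Mukaiyama aldol: the chiral phosphoramide-bound trichlorosilyl cation binds the enal and the enol silane adds 1,2 to its Si face, setting the first stereocentre (C5, S), and the fluoride/phosphate work-up cleaves the silyl aldolate and both aryl O–TMS groups.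

**Step 4**
Reactants: 5
Product: 6, (1E,3S,5S)-1,7-bis(4-hydroxyphenyl)hept-1-ene-3,5-diol (syn-1,3-diol)
Conditions: Et2BOMe (2.2 equiv), THF/MeOH 4:1, −78 °C; NaBH4 (1.5 equiv), −78 °C; pH 7 buffer, then MeOH co-evaporation
Reagents that add atoms: none (hydride only)
Why: Narasaka–Prasad reduction: Et2BOMe locks the β-hydroxy ketone in a six-membered boron chelate and external hydride adds axially to give the 1,3-syn diol (the former ketone carbon becomes C5 of 6, S), leaving the non-conjugated styrene and the phenols untouched.

**Step 5**
Reactants: 6 (two molecules)
Product: 7, blepharocalyxin C, (2S,3S,4S,6S)-2-(4-hydroxyphenyl)-6-[2-(4-hydroxyphenyl)ethyl]-3-[(1E,3S,5S)-5-hydroxy-1,7-bis(4-hydroxyphenyl)hept-1-en-3-yl]oxan-4-ol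
Conditions: TRIP (10 mol %, the enantiomer that sets the side-chain CH as S), 4 Å MS, PhCF3/MeCN 3:1, 0.2 M, 0 °C → rt; stop at about 60% conversion, recover 6
Reagents that add atoms: none (H2O is lost)
Why: Proposed new method: a chiral-phosphoric-acid-catalysed dehydrative homodimerisation (1,8-addition/oxa-1,6-addition cascade) in which the acid ionises the p-hydroxycinnamyl alcohol of one molecule of 6 to a phosphate-bound vinylogous p-quinone methide (sieves suppress water return, so un-ionised 6 is not epimerised), the p-hydroxystyrene of a second molecule (a vinylogous enol, ArOH hydrogen-bonded to P=O) attacks its far terminus through the β-carbon (1,8-attack keeps the E-styrene conjugated) on the alkene face anti to its allylic C–O (Kishi/inside-alkoxy model, sets ring C3 as S), the catalyst pocket selects the face of the planar electrophile terminus (sets the side-chain CH), and the new p-quinone methide is closed by the δ-OH through a chair with the aryl and both carbon chains equatorial (sets ring C2, 2,6-cis, self-correcting by reversible benzylic C–O ionisation; the 4-OH is axial because 6 is the syn-diol); the closest known reaction types are CPA-catalysed 1,6-/1,8-conjugate additions to in situ generated p-quinone methides and CPA-catalysed annulations of hydroxystyrenes.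

## Compound list

1 | 4-(4-hydroxyphenyl)butan-2-one | CC(=O)CCc1ccc(O)cc1 | starting material
2 | trimethyl({4-[4-(trimethylsilyloxy)phenyl]but-1-en-2-yl}oxy)silane | C=C(CCc1ccc(O[Si](C)(C)C)cc1)O[Si](C)(C)C | intermediate
3 | (E)-3-(4-hydroxyphenyl)prop-2-enal | O=C/C=C/c1ccc(O)cc1 | starting material
4 | (E)-3-[4-(trimethylsilyloxy)phenyl]prop-2-enal | O=C/C=C/c1ccc(O[Si](C)(C)C)cc1 | intermediate
5 | (5S,6E)-5-hydroxy-1,7-bis(4-hydroxyphenyl)hept-6-en-3-one | O=C(CCc1ccc(O)cc1)C[C@H](O)/C=C/c1ccc(O)cc1 | intermediate
6 | (1E,3S,5S)-1,7-bis(4-hydroxyphenyl)hept-1-ene-3,5-diol | Oc1ccc(/C=C/[C@@H](O)C[C@@H](O)CCc2ccc(O)cc2)cc1 | intermediate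
7 | blepharocalyxin C | Oc1ccc(/C=C/[C@H](C[C@@H](O)CCc2ccc(O)cc2)[C@@H]2[C@@H](c3ccc(O)cc3)O[C@@H](CCc3ccc(O)cc3)C[C@@H]2O)cc1 | target

## Totals and risks

Total steps: 5. Longest linear sequence: 4 (steps 1, 3, 4, 5).

Steps most likely to fail:

1. **Step 5 (proposed new dimerisation).** Risks:
   - 1,6- instead of 1,8-attack on the quinone methide.
   - Oligomerisation through the product's remaining styrene.
   - Internal trapping of the quinone methide by its own 5-OH to a 2-aryl-3,6-dihydropyran (expected to be reversible).
   - Ring closure by the side-chain OH instead of the ring-forming OH. For the desired side-chain epimer this would force the C3 chain axial, so it should be disfavoured.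
   - Poor catalyst control at the side-chain CH.

   Fallback (known chemistry, different strategy): TFA-mediated Prins cyclisation of 4-(TBSO)benzaldehyde with an (E)-homoallylic alcohol that already carries the side chain, the styryl group masked as CH2OPG. This gives the all-equatorial 2-aryl-3-alkyl-4-acyloxy-tetrahydropyran. Then invert C4 by Dess–Martin oxidation/L-Selectride reduction, unmask to the aldehyde, install the E-styrene by Horner–Wadsworth–Emmons olefination with a 4-silyloxybenzylphosphonate, and desilylate.

2. **Step 3 (asymmetric aldol).** Risks: modest er with an aliphatic methyl-ketone enol silane, and the electron-rich, TMS-protected enal under SiCl4. A moderate er is partly tolerated, because homodimerisation in step 5 statistically enriches the homochiral dimer.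

   Fallback: set the C5 carbinol first by proline-catalysed α-aminoxylation of 4-(4-silyloxyphenyl)butanal, convert to the terminal epoxide, open with the lithiated dithiane of 4-silyloxycinnamaldehyde, hydrolyse the dithiane to the β-hydroxy enone, and reduce with Et2BOMe/NaBH4 to the same syn-diol 6.

3. **Step 1 (one-pot kinetic bis-silylation).** Risks: regioisomeric internal enol silane, and loss of the labile aryl O–TMS before or during the aldol.

   Fallback: switch from transient to persistent protection. Make the TBS ethers of 1 and 3 in separate steps, form the enol silane from the TBS ether, and add a dedicated TBAF/AcOH desilylation after step 4 (7 steps in total).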